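## Analysis of the target

Numbering used throughout: ring A is C1(=O)–C2–C3–C4–C5=C6, ring B is C2–C7–C8=C9–C10–C3, ring C is C3–C10–C11–C12–C4 and ring D is C4–C12–C13–O–C5. C2 carries geranyl, C6 prenyl, C9 one methyl and C13 two methyls.

The target is a compact tetracycle with all ring fusions cis: a cyclohexenone (ring A), a methylcyclohexene (ring B), a cyclopentane (ring C) and a 2,2-dimethyltetrahydrofuran (ring D) that ties the C5=C6 enol ether to C4. Five contiguous stereocentres are present (C2, C3, C4, C10, C12). C7, C10 and C12 lie on one face of ring A; geranyl and the two tertiary hydroxyls on C3 and C4 lie on the other, so the diol is cis and H10 and H12 are syn to the hydroxyls on ring C. Sensitive groups are four trisubstituted alkenes (acid, electrophiles), the vinylogous ester O–C5=C6–C1=O, and a ditertiary diol whose C3 hydroxyl is β to the C1 carbonyl and therefore open to retro-aldol cleavage under base. The difficulty is the cluster C2–C3–C4: three adjacent fully substituted carbons, two of them oxygenated, at the junction of all four rings. The plan rests on one feature: the chain C7–C13 leaves ring A at quaternary C2 and returns to it three times, at the vicinal carbinols C3 and C4 and at the oxygen on C5. Read backwards, C3 and C4 are the two carbons of a 1,2-diketone and C5–O is the enol of a vinylogous acid, so a monocyclic ring A triketone can take up the chain at all three points.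

## Retrosynthetic reasoning

**C9 methyl (26 back to 21).** The C9–CH3 bond is cut and the C8=C9 alkene is traced to a C9 ketone, through enol triflate 24 and the silyl-protected compounds 25 and 22. The ketone is wanted because it is the only handle that can make C10 nucleophilic. Forward, enolisation has to go to the C8 methylene and not to the ring-fusion methine C10, and the C3 carbinol (β to two carbonyls) must be masked during the basic steps.

**Three ring bonds (21 back to 19).** C3–C10, C4–C12 and C13–O are cut together. This removes rings B, C and D and four stereocentres (C3, C4, C10, C12) at once and leaves the monocyclic hydroxy-triketone 19, whose only stereocentre is C2. The cut is made here because each bond, once formed, places the partners of the next: ring B (ketol 20) brings C12 over C4, and ring C brings C13 next to the oxygen on C5. Forward, C10 must add to C3 and not to C1, the chain alkene must add to C4, and the cation must be taken by O5 rather than lose a proton.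

**Quaternary C2 (19 back to 18, then to 12 and 17).** The C2–C7 bond is cut as a conjugate addition of hydroxyquinone 12 to vinyl ketone 17. C2 is the one stereocentre the cascade cannot make, so it has to be set here by a chiral catalyst. The donor must be nucleophilic at C2 only. A donor with both flanking oxygens (O3 and O5) free would react equally at C2 and at C6, so O5 is kept as a methyl ether in 12 and 18 and is unmasked afterwards (18 to 19).

**Ring A substitution (12 back to 11, 10, 7, 4, 3 and 1).** The quinone is traced to the resorcinol 11 and its bis-acetal 10. The C2–geranyl and C6–prenyl bonds are cut to the allylic bromides 5 and 8 and are made by two directed metalations (7, then 10). A symmetrical arene with the same group on both flanking oxygens would leave O3 and O5 indistinguishable once both side chains are on. Aldehyde 1 avoids this: its formyl carbon becomes O1, its free hydroxyl becomes O3 and its two methoxy groups become O4 and O5. In bis-acetal 4 the site between the two acetal oxygens is metalated first, so geranyl enters next to the oxygen that will be the free hydroxyl of 12.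

**Vinyl ketone (17 back to 15 and 13).** The enone carbon is added to the methyl group of ketone 13 by a Mannich reaction (15) and elimination. The vinyl ketone is made last and used at once.

## Alternatives that were turned down

**Alternative 1:** The C3–C4 bond is cut. A ring B ketone A1 that carries an α-keto ester on the C10 side chain would be reduced by SmI2 (divalent samarium) at the keto ester carbonyl C4, and the ketyl would add to the ring ketone C3 to give the bicyclic cis-diol ester A2 (rings B and C).
- For it: ketyl–carbonyl coupling through a samarium chelate is a dependable way to a cis-1,2-diol on a five-membered ring, and on this point it is stronger than the Prins closure used here.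
- Against it: A1 must already hold C2, C10 and C12 in the right configuration, built one by one. C10 in A1 is α to the ketone and allylic to C8=C9, so it can epimerise and the alkene can move into conjugation. After A2, rings A and D are still open.
- Comparison: one ring per key step against three. The chosen route offers in exchange that only C2 has to be made by hand.

**Alternative 2:** The C2–C7 bond is cut. Phenol A3, which carries a (Z)-allylic carbonate on C3, would be ionised by Pd2(dba)3 (zerovalent palladium) with a chiral diphosphine, and the phenoxide would attack through C2 to give the bicyclic cyclohexa-2,4-dienone A4 (rings A and B).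
- For it: quaternary C2 comes from a flat arene under catalyst control, and the C8=C9 alkene with its methyl is already in place, so the triflate and cuprate steps of the present route would not be needed. On that point it is stronger.
- Against it: A4 has no oxygen on C3 (C3=C4 is an enol ether). C3 and C4 would have to be oxidised in the presence of four other alkenes, and C4–C12 and C13–O would still have to be made at a fully substituted carbon. The benzylic, allylic stereocentre C10 of A3 must be set before the key step and competes with the catalyst. O-allylation is a further side path.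
- Comparison: the chosen route carries every ring A oxygen from the arene, so no late oxidation is needed.

**Alternative 3:** Only C3–C10 is cut. The achiral trione A5 would be cyclised by a proline-type catalyst, whose enamine at C9 adds through C10 to one of the two enantiotopic ring carbonyls to give the cis-fused ketol A6 (rings A and B).
- For it: this is the best-precedented enantioselective event of all four plans (Hajos–Parrish type). It sets C2, C3 and C10 in one catalytic step and needs no separate asymmetric Michael addition. On enantiocontrol it is stronger than the chosen route.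
- Against it: A5 is a cyclohexane-1,3,5-trione with two ring methylenes and will be largely enolised, which removes both the symmetry and the electrophilicity the aldol needs. A6 lacks the C4 oxygen and the C6 prenyl group, and C4 is a nucleophilic methylene, so the C4–C12 bond would need an oxidative or umpolung step.
- Comparison: many operations remain after A6. The chosen route pays with a less precedented Michael addition, but the cascade precursor 19 is already complete in carbon and oxygen.

Key step: step 11

Remarks on the chemistry:
- The catalyst of step 9 is used as the pseudoenantiomer that gives the (R) configuration at C2; the sense of induction is not assigned in advance.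
- Compounds 1, 5, 8 and 13 are taken as commercial.

## Route

Step 1
Reactants: 1 3-hydroxy-4,5-dimethoxybenzaldehyde
Product: 3 4,5-dimethoxybenzene-1,3-diol, via aryl formate 2 (not isolated)
Conditions: H2O2 (30% aq.), H2SO4 (cat.), MeOH, rt
Reagents that add atoms: hydrogen peroxide, OO
Why: Acid-catalysed Dakin oxidation: the perhydrate of the aldehyde undergoes Baeyer–Villiger-type aryl migration, helped by the para methoxy group, and formate 2 is methanolysed in the same flask.

Step 2
Reactants: 3 4,5-dimethoxybenzene-1,3-diol
Product: 4 1,2-dimethoxy-3,5-bis(methoxymethoxy)benzene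
Conditions: MeOCH2Cl, i-Pr2NEt, CH2Cl2, 0 °C → rt
Reagents that add atoms: chloromethyl methyl ether, COCCl
Why: O-Alkylation of both phenols gives the bis-acetal; the two acetal oxygens direct both later metalations.

Step 3
Reactants: 4 1,2-dimethoxy-3,5-bis(methoxymethoxy)benzene; 5 geranyl bromide
Product: 7 4-[(2E)-3,7-dimethylocta-2,6-dienyl]-1,2-dimethoxy-3,5-bis(methoxymethoxy)benzene, via aryllithium 6 (not isolated)
Conditions: n-BuLi, THF, 0 °C; then CuBr·SMe2 (10 mol %), 5, −78 °C → rt
Reagents that add atoms: none
Why: Directed ortho-metalation: the position between the two methoxymethoxy groups is the most acidic and best chelated site, and copper-catalysed SN2 coupling of 6 with the allylic bromide keeps the (E) geometry and the linear attachment.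

Step 4
Reactants: 7 4-[(2E)-3,7-dimethylocta-2,6-dienyl]-1,2-dimethoxy-3,5-bis(methoxymethoxy)benzene; 8 prenyl bromide
Product: 10 4-[(2E)-3,7-dimethylocta-2,6-dienyl]-1,2-dimethoxy-3,5-bis(methoxymethoxy)-6-(3-methylbut-2-enyl)benzene, via aryllithium 9 (not isolated)
Conditions: n-BuLi, TMEDA, THF, −20 → 0 °C; then CuBr·SMe2 (10 mol %), 8, −78 °C → rt
Reagents that add atoms: none
Why: Second directed ortho-metalation at the only remaining ring hydrogen (between a methoxymethoxy and a methoxy group), then the same copper-catalysed allylation; complex-induced proximity should favour ring metalation over removal of a benzylic-allylic hydrogen of the geranyl group.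

Step 5
Reactants: 10 the bis-acetal from step 4
Product: 11 2-[(2E)-3,7-dimethylocta-2,6-dienyl]-4,5-dimethoxy-6-(3-methylbut-2-enyl)benzene-1,3-diol
Conditions: HCl (3 M aq., cat.), MeOH, 40 °C, argon
Reagents that add atoms: none
Why: Acid-catalysed acetal exchange with methanol removes both methoxymethyl groups as dimethoxymethane under conditions mild enough to leave the ortho prenyl and geranyl groups uncyclised; the air-sensitive resorcinol is used directly.

Step 6
Reactants: 11 the resorcinol from step 5
Product: 12 3-[(2E)-3,7-dimethylocta-2,6-dienyl]-2-hydroxy-6-methoxy-5-(3-methylbut-2-enyl)cyclohexa-2,5-diene-1,4-dione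
Conditions: PhI(OAc)2, MeCN/H2O, 0 °C
Reagents that add atoms: water, O
Why: Oxidative demethylation of a para-methoxyphenol: the phenoxonium ion is attacked by water at the methoxy-bearing para carbon and loses methanol to give the para-quinone, while the second phenol survives as the hydroxyl next to geranyl; oxidation through either phenol converges on the same tautomeric hydroxyquinone.

Step 7
Reactants: 13 6-methylhept-5-en-2-one
Product: 15 1-(dimethylamino)-7-methyloct-6-en-3-one, via lithium enolate 14 (not isolated)
Conditions: LiN(i-Pr)2, THF, −78 °C; then Me2N=CH2+ I−, −78 °C → rt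
Reagents that add atoms: N,N-dimethylmethyleneiminium iodide, C[N+](C)=C.[I-]
Why: Kinetic deprotonation on the methyl side and Mannich reaction of enolate 14 with the preformed iminium salt.

Step 8
Reactants: 15 1-(dimethylamino)-7-methyloct-6-en-3-one
Product: 17 7-methylocta-1,6-dien-3-one, via methiodide 16 (not isolated)
Conditions: MeI, Et2O, rt; then NaHCO3 (aq.), CH2Cl2, rt
Reagents that add atoms: none
Why: Quaternisation and E1cB (Hofmann-type) loss of trimethylamine from the β-ammonio ketone 16 give the vinyl ketone, which is used at once to avoid polymerisation.

Step 9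
Reactants: 12 the hydroxyquinone from step 6; 17 7-methylocta-1,6-dien-3-one
Product: 18 (3R)-3-[(2E)-3,7-dimethylocta-2,6-dienyl]-6-methoxy-5-(3-methylbut-2-enyl)-3-(7-methyl-3-oxooct-6-enyl)cyclohex-5-ene-1,2,4-trione
Conditions: cinchona-derived squaramide (N-[3,5-bis(trifluoromethyl)phenyl] squaramide of 9-amino-9-deoxy-epi-quinine or 9-amino-9-deoxy-epi-quinidine, 10 mol %; whichever delivers (R)-18), toluene, −20 °C
Reagents that add atoms: none
Why: Proposed new method: the quinuclidine of the catalyst deprotonates the acidic hydroxyquinone to an ammonium hydroxyquinonate held at its O3/O4 edge while the squaramide N–H groups bind the carbonyl of 17, so the enone is delivered to one enantiotopic face of the planar donor, and C2, the only nucleophilic carbon because O5 is methylated, becomes the (R)-configured quaternary centre; the closest known reaction types are the cinchona-amine-catalysed enantioselective Michael additions of 2-substituted cyclic 1,3-dicarbonyl compounds to alkyl vinyl ketones and of 2-hydroxy-1,4-naphthoquinone to enones, which have not been extended to a fully substituted hydroxybenzoquinone as a pro-quaternary donor.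

Step 10
Reactants: 18 the methyl ether from step 9
Product: 19 (3R)-3-[(2E)-3,7-dimethylocta-2,6-dienyl]-6-hydroxy-5-(3-methylbut-2-enyl)-3-(7-methyl-3-oxooct-6-enyl)cyclohex-5-ene-1,2,4-trione
Conditions: LiCl, DMSO, 90 °C; then aq. NH4Cl
Reagents that add atoms: none
Why: SN2 demethylation of a vinylogous methyl ester by chloride, the method used to unmask polyprenylated cyclic β-diketones; the leaving group is the stabilised O5–C5=C6–C1=O anion, and no nucleophile is present that could add to the 1,2-diketone or open ring A by retro-Claisen cleavage.

Step 11
Reactants: 19 the hydroxy-triketone from step 10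
Product: 21 tetracyclic C9 ketone with rings A to D closed (C3-OH and C4-OH cis to each other and to geranyl; C7 C10 C12 on the opposite face of ring A; H10 and H12 syn to the hydroxyls), via bicyclic ketol 20 (not isolated)
Conditions: pyrrolidine (30 mol %), AcOH (30 mol %), CH2Cl2, 0 °C → rt; then BF3·OEt2, −78 → −30 °C
Reagents that add atoms: none
Why: Proposed new method: the pyrrolidine enamine of the C9 ketone (C9=C10 isomer) adds to the C3 carbonyl in a 6-(enolendo)-exo-trig aldol that closes ring B, the known second stage of a Robinson annulation; C1 is just as close to C10, but it belongs to the O5–C5=C6–C1=O vinylogous acid and is deactivated, whereas C3 is half of a 1,2-diketone. The three-atom tether C7–C8–C9 reaches only the face of ring A that carries C7, so the new C3 hydroxyl is cis to geranyl (C3 controlled by C2), and C10 stays epimerisable through the enamine, so only the epimer of 20 with C11 cis to C4 reacts on. BF3·OEt2 then binds the C4 ketone of 20 (the carbonyl of an α-hydroxy enedione), C12 of the chain alkene attacks it from the same face in a 5-exo-trig Prins closure of ring C, which puts the C4 hydroxyl cis to the C3 hydroxyl (C4 controlled by C10), and the tertiary C13 cation is captured by the enol oxygen on C5 to close the five-membered ring D. The closest known reaction type for this second stage is the Lewis-acid Prins cyclisation of an alkene onto an activated ketone with capture of the cation by an internal oxygen. C12 is set in an open transition state in which the CMe2 terminus turns away from the BF3-bound oxygen and towards C5; the epimer with C13 syn to O4 cannot reach O5 and is expected to revert by retro-Prins fragmentation of the β-alkoxy cation, so ring D closure drains the productive isomer. The step needs C3 over C1 and C4 in the aldol (electronic, as above; the C8 enamine could only form a strained bridged ketol at C4, reversibly), survival of the ketol without dehydration (low temperature, substoichiometric amine salt), and reaction of the chain alkene in preference to the prenyl and geranyl alkenes (only the chain alkene is held within bonding distance of C4 once ring B exists). No atom is lost: 21 is an isomer of 19, and its four new stereocentres (C3, C4, C10, C12) all follow from C2.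

Step 12
Reactants: 21 the tetracyclic C9 ketone
Product: 22 C3,C4-bis(trimethylsilyl) ether of 21
Conditions: Me3SiOTf, 2,6-lutidine, CH2Cl2, −78 → 0 °C
Reagents that add atoms: trimethylsilyl trifluoromethanesulfonate, C[Si](C)(C)OS(=O)(=O)C(F)(F)F
Why: Silylation of both tertiary alcohols with a silyl triflate and a hindered pyridine base; the ethers block retro-aldol cleavage at the C3 carbinol (β to the C1 and C9 carbonyls) and O-sulfonylation in the next step.

Step 13
Reactants: 22 the bis-silyl ether
Product: 24 C8=C9 enol triflate of 22, via potassium enolate 23 (not isolated)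
Conditions: KN(SiMe3)2, THF, −78 °C; then PhNTf2, −78 → −20 °C
Reagents that add atoms: N-phenylbis(trifluoromethanesulfonimide), O=S(=O)(N(c1ccccc1)S(=O)(=O)C(F)(F)F)C(F)(F)F
Why: Kinetic deprotonation by the bulky amide occurs at the C8 methylene and not at the hindered ring-fusion methine C10, and enolate 23 is O-sulfonylated by the triflimide; no other carbonyl has an α-hydrogen.

Step 14
Reactants: 24 the enol triflate
Product: 25 C3,C4-bis(trimethylsilyl) ether of the target
Conditions: Me2CuLi (from MeLi and CuI), THF, −20 → 0 °C
Reagents that add atoms: lithium dimethylcuprate, [Li+].C[Cu-]C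
Why: Coupling of an alkenyl triflate with a lithium dialkylcuprate replaces the triflate by methyl without moving the C8=C9 alkene; the hindered vinylogous ester of ring A is not attacked at low temperature.

Step 15
Reactants: 25 the bis-silyl ether of the target
Product: 26 CNP0323114.1 (target)
Conditions: HF·pyridine, pyridine, THF, 0 °C
Reagents that add atoms: none
Why: Buffered fluoride cleaves the two trimethylsilyl ethers and leaves the alkenes and the vinylogous ester untouched; no stereocentre is affected.

## Compound list

1 | 3-hydroxy-4,5-dimethoxybenzaldehyde | O=Cc1cc(O)c(OC)c(OC)c1 | starting material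
2 | 3-hydroxy-4,5-dimethoxyphenyl formate | O=COc1cc(O)c(OC)c(OC)c1 | intermediate (not isolated)
3 | 4,5-dimethoxybenzene-1,3-diol | Oc1cc(O)c(OC)c(OC)c1 | intermediate
4 | 1,2-dimethoxy-3,5-bis(methoxymethoxy)benzene | COCOc1cc(OCOC)c(OC)c(OC)c1 | intermediate
5 | geranyl bromide, (2E)-1-bromo-3,7-dimethylocta-2,6-diene | CC(C)=CCC/C(C)=C/CBr | starting material
6 | 3,4-dimethoxy-2,6-bis(methoxymethoxy)phenyllithium | [Li]c1c(OCOC)cc(OC)c(OC)c1OCOC | intermediate (not isolated)
7 | 4-[(2E)-3,7-dimethylocta-2,6-dienyl]-1,2-dimethoxy-3,5-bis(methoxymethoxy)benzene | CC(C)=CCC/C(C)=C/Cc1c(OCOC)cc(OC)c(OC)c1OCOC | intermediate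
8 | prenyl bromide, 1-bromo-3-methylbut-2-ene | CC(C)=CCBr | starting material
9 | 3-[(2E)-3,7-dimethylocta-2,6-dienyl]-5,6-dimethoxy-2,4-bis(methoxymethoxy)phenyllithium | CC(C)=CCC/C(C)=C/Cc1c(OCOC)c([Li])c(OC)c(OC)c1OCOC | intermediate (not isolated)
10 | 4-[(2E)-3,7-dimethylocta-2,6-dienyl]-1,2-dimethoxy-3,5-bis(methoxymethoxy)-6-(3-methylbut-2-enyl)benzene | CC(C)=CCC/C(C)=C/Cc1c(OCOC)c(CC=C(C)C)c(OC)c(OC)c1OCOC | intermediate
11 | 2-[(2E)-3,7-dimethylocta-2,6-dienyl]-4,5-dimethoxy-6-(3-methylbut-2-enyl)benzene-1,3-diol | CC(C)=CCC/C(C)=C/Cc1c(O)c(CC=C(C)C)c(OC)c(OC)c1O | intermediate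
12 | 3-[(2E)-3,7-dimethylocta-2,6-dienyl]-2-hydroxy-6-methoxy-5-(3-methylbut-2-enyl)cyclohexa-2,5-diene-1,4-dione | CC(C)=CCC/C(C)=C/CC1=C(O)C(=O)C(OC)=C(CC=C(C)C)C1=O | intermediate
13 | 6-methylhept-5-en-2-one | CC(=O)CCC=C(C)C | starting material
14 | lithium 6-methylhepta-1,5-dien-2-olate | [Li]OC(=C)CCC=C(C)C | intermediate (not isolated)
15 | 1-(dimethylamino)-7-methyloct-6-en-3-one | CN(C)CCC(=O)CCC=C(C)C | intermediate
16 | N,N,N,7-tetramethyl-3-oxooct-6-en-1-aminium iodide | C[N+](C)(C)CCC(=O)CCC=C(C)C.[I-] | intermediate (not isolated)
17 | 7-methylocta-1,6-dien-3-one | C=CC(=O)CCC=C(C)C | intermediate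
18 | (3R)-3-[(2E)-3,7-dimethylocta-2,6-dienyl]-6-methoxy-5-(3-methylbut-2-enyl)-3-(7-methyl-3-oxooct-6-enyl)cyclohex-5-ene-1,2,4-trione | CC(C)=CCC/C(C)=C/C[C@@]1(CCC(=O)CCC=C(C)C)C(=O)C(=O)C(OC)=C(CC=C(C)C)C1=O | intermediate
19 | (3R)-3-[(2E)-3,7-dimethylocta-2,6-dienyl]-6-hydroxy-5-(3-methylbut-2-enyl)-3-(7-methyl-3-oxooct-6-enyl)cyclohex-5-ene-1,2,4-trione | CC(C)=CCC/C(C)=C/C[C@@]1(CCC(=O)CCC=C(C)C)C(=O)C(=O)C(O)=C(CC=C(C)C)C1=O | intermediate (cascade precursor)
20 | ring A/ring B cis-fused ketol: C3-OH cis to geranyl, C10 bearing the 4-methylpent-3-enyl chain cis to C4, C9 ketone | CC(C)=CCC/C(C)=C/C[C@]12CCC(=O)[C@H](CCC=C(C)C)[C@]2(O)C(=O)C(O)=C(CC=C(C)C)C1=O | intermediate (not isolated)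
21 | tetracyclic C9 ketone, rings A to D closed, cis-diol, all ring fusions cis | CC(C)=CCC/C(C)=C/C[C@]12CCC(=O)[C@@H]3C[C@@H]4C(C)(C)OC(=C(CC=C(C)C)C1=O)[C@]4(O)[C@@]32O | intermediate
22 | C3,C4-bis(trimethylsilyl) ether of 21 | CC(C)=CCC/C(C)=C/C[C@]12CCC(=O)[C@@H]3C[C@@H]4C(C)(C)OC(=C(CC=C(C)C)C1=O)[C@]4(O[Si](C)(C)C)[C@@]32O[Si](C)(C)C | intermediate
23 | potassium C8=C9 enolate of 22 | CC(C)=CCC/C(C)=C/C[C@]12CC=C(O[K])[C@@H]3C[C@@H]4C(C)(C)OC(=C(CC=C(C)C)C1=O)[C@]4(O[Si](C)(C)C)[C@@]32O[Si](C)(C)C | intermediate (not isolated)
24 | C8=C9 enol triflate of 22 | CC(C)=CCC/C(C)=C/C[C@]12CC=C(OS(=O)(=O)C(F)(F)F)[C@@H]3C[C@@H]4C(C)(C)OC(=C(CC=C(C)C)C1=O)[C@]4(O[Si](C)(C)C)[C@@]32O[Si](C)(C)C | intermediate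
25 | C3,C4-bis(trimethylsilyl) ether of the target | CC(C)=CCC/C(C)=C/C[C@]12CC=C(C)[C@@H]3C[C@@H]4C(C)(C)OC(=C(CC=C(C)C)C1=O)[C@]4(O[Si](C)(C)C)[C@@]32O[Si](C)(C)C | intermediate
26 | CNP0323114.1 | CC(C)=CCC/C(C)=C/C[C@]12CC=C(C)[C@@H]3C[C@@H]4C(C)(C)OC(=C(CC=C(C)C)C1=O)[C@]4(O)[C@@]32O | target

## Step count and least certain steps

Total step count: 15. Longest linear sequence: 13 (steps 1 to 6 and 9 to 15); the vinyl ketone branch is steps 7 and 8.

**Step 11 (key step).**
- What may go wrong: dehydration of the ring B ketol through the enamine (the normal Robinson outcome); condensation of the amine with the ring A vinylogous acid; loss of a proton from the C13 cation instead of capture by O5; closure with C13 on the wrong side of ring C; acid-induced cyclisation of the C6 prenyl group onto O5.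
- Fallback (known reaction types, run stepwise from 19): the amine stage alone is quenched and ketol 20 is isolated. SnCl4 in CH2Cl2 at −78 °C then effects a Prins cyclisation terminated by chloride to give the tricyclic tertiary chloride F1. AgOTf with 2,6-di-tert-butylpyridine ionises the chloride and the C5 enol closes ring D, which returns to 21.

**Step 9.**
- What may go wrong: poor facial selectivity at the planar hydroxyquinonate; reversal of the addition (retro-Michael); amine-induced oligomerisation of the vinyl ketone.
- Fallback (known chemistry, from 12 and 17): triethylamine-promoted Michael addition, the first stage of a Robinson annulation, gives the racemic adduct F2. Its enantiomers are separated by preparative chromatography on a polysaccharide chiral stationary phase, which returns to 18.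

**Step 10.**
- What may go wrong: retro-Michael loss of the side chain or premature, uncontrolled aldol closure and dehydration at the temperature the demethylation needs.
- Fallback (from 18): ring B is closed first on the methyl ether with pyrrolidinium acetate to give the methyl ether ketol F3, in which C2–C7 can no longer fragment directly. LiCl demethylation of F3 then gives 20 as an isolated compound, which is taken through the BF3·OEt2 stage of step 11 to 21.

**Step 4.**
- What may go wrong: deprotonation at the benzylic-allylic CH2 of the geranyl group instead of the ring, or SN2′ attack giving the 1,1-dimethylallyl isomer.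
- Fallback (from 7): the single free ring position is brominated with N-bromosuccinimide in MeCN at low temperature to give aryl bromide F4. Bromine–lithium exchange with t-BuLi at −78 °C, which is faster than any deprotonation, and the same copper-catalysed prenylation return to 10.

**Step 13.**
- What may go wrong: enolisation towards C10, retro-aldol opening at C3 if a silyl group is lost, or slow O-sulfonylation of the hindered enolate.
- Fallback (from 22): MeCeCl2 (from MeLi and CeCl3) adds to the C9 ketone to give the tertiary carbinol F5 (either C9 epimer). Dehydration with the Burgess reagent towards the C8 methylene returns to 25; regiochemistry of this elimination would have to be checked.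

## Further compounds

F1 | step 11 | tricyclic tertiary chloride (rings A, B, C closed; C12 bearing CMe2Cl cis to C5; C5 enol free) | CC(C)=CCC/C(C)=C/C[C@]12CCC(=O)[C@@H]3C[C@H](C(C)(C)Cl)[C@](O)(C(O)=C(CC=C(C)C)C1=O)[C@@]32O
F2 | step 9 | racemic 18 | CC(C)=CCC/C(C)=C/CC1(CCC(=O)CCC=C(C)C)C(=O)C(=O)C(OC)=C(CC=C(C)C)C1=O
F3 | step 10 | O5-methyl ether of ketol 20 | CC(C)=CCC/C(C)=C/C[C@]12CCC(=O)[C@H](CCC=C(C)C)[C@]2(O)C(=O)C(OC)=C(CC=C(C)C)C1=O
F4 | step 4 | 1-bromo-3-[(2E)-3,7-dimethylocta-2,6-dienyl]-5,6-dimethoxy-2,4-bis(methoxymethoxy)benzene | CC(C)=CCC/C(C)=C/Cc1c(OCOC)c(Br)c(OC)c(OC)c1OCOC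
F5 | step 13 | C9 methyl carbinol of 22 (C9 configuration not defined) | CC(C)=CCC/C(C)=C/C[C@]12CCC(C)(O)[C@@H]3C[C@@H]4C(C)(C)OC(=C(CC=C(C)C)C1=O)[C@]4(O[Si](C)(C)C)[C@@]32O[Si](C)(C)C
A1 | alternative 1 | ring B β,γ-unsaturated ketone with α-keto ester side chain (substrate of the samarium coupling) | CC(C)=CCC/C(C)=C/C[C@@]1(C(=O)CCC=C(C)C)CC=C(C)[C@H](C[C@H](C(C)(C)O[Si](CC)(CC)CC)C(=O)C(=O)OC)C1=O
A2 | alternative 1 | bicyclic cis-diol ester (rings B and C) | CC(C)=CCC/C(C)=C/C[C@@]1(C(=O)CCC=C(C)C)CC=C(C)[C@@H]2C[C@H](C(C)(C)O[Si](CC)(CC)CC)[C@](O)(C(=O)OC)[C@]12O
A3 | alternative 2 | phenol with (Z)-allylic methyl carbonate on C3 (substrate of the palladium step) | CC(C)=CCC/C(C)=C/Cc1c(O)c(CC=C(C)C)c(OC)c(OC)c1[C@@H](CC=C(C)C)/C(C)=C\COC(=O)OC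
A4 | alternative 2 | bicyclic cyclohexa-2,4-dienone (rings A and B) | CC(C)=CCC/C(C)=C/C[C@]12CC=C(C)[C@H](CC=C(C)C)C2=C(OC)C(OC)=C(CC=C(C)C)C1=O
A5 | alternative 3 | 2-geranyl-2-(7-methyl-3-oxooct-6-enyl)cyclohexane-1,3,5-trione | CC(C)=CCC/C(C)=C/CC1(CCC(=O)CCC=C(C)C)C(=O)CC(=O)CC1=O
A6 | alternative 3 | cis-fused bicyclic ketol (rings A and B) | CC(C)=CCC/C(C)=C/C[C@]12CCC(=O)[C@H](CC=C(C)C)[C@]2(O)CC(=O)CC1=O
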